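**Retrosynthetic overview**

1. Selaginellin A (19) ⇐ O-demethylation of quinone methide 18 ⇐ key step: one-flask anionic [5+1] benzannulation of the bis-vinyl carbinol 12 with diphenyl carbonate. The ring-closing bond is carbonyl carbon C1 to the neighbouring CH (C6), made by 6π electrocyclisation of a dienylketene, followed by enolisation and loss of water.
2. Enabling feature: in the cyclohexa-2,5-dienone ring, C1 (C=O) lies para to C4, which carries the exocyclic C=C(aryl)(phenyl). The ring is mirror-symmetric about the O=C1···C4 axis (two identical CH=CH arms, C2=C3 and C5=C6) and is the dehydrated form of a para-hydroxyphenyl diaryl carbinol. C2 to C6 can therefore come from a 3-substituted pentadienyl unit, C1 from a one-carbon carbonyl donor, and the ring can be closed at the phenol oxidation level.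
3. 12 ⇐ diaryl ketone 8 + pentadienylzinc chloride (addition at the central carbon places both vinyl arms on C4).
4. 8 ⇐ 2,4-dibromotoluene (1): lithiation between the two bromines and benzoylation, then site-selective Suzuki–Miyaura and Sonogashira couplings.
5. Ring order: the central benzene ring and the three aryl rings are bought; the only ring made is the dienone ring, in step 5.

Key step: step 5

Assumption: the target has no stereocentre and no configurationally fixed axis, so carbinol 12 and the species derived from it are used as racemates.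

**Route**

Step 1
Reactants: 1 2,4-dibromotoluene; 2 N-methoxy-N-methylbenzamide
Product: 4 (2,6-dibromo-3-methylphenyl)(phenyl)methanone, via (2,6-dibromo-3-methylphenyl)lithium 3 (not isolated)
Conditions: LiN(iPr)2 (1.05 equiv), THF, −78 °C; then 2 (1.1 equiv), −78 to −40 °C; 1 M HCl
Reagents that add atoms: none
Why: The C–H flanked by both bromine atoms is the most acidic ring position, so amide-base ortho-lithiation should occur there, and the Weinreb ketone synthesis should stop at the ketone because the chelated tetrahedral adduct survives until work-up.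

Step 2
Reactants: 4 (2,6-dibromo-3-methylphenyl)(phenyl)methanone; 5 (4-methoxyphenyl)boronic acid
Product: 6 [2-bromo-6-(4-methoxyphenyl)-3-methylphenyl](phenyl)methanone
Conditions: 5 (1.05 equiv), Pd(PPh3)4 (3 mol %), K2CO3 (2 equiv), toluene/EtOH/H2O, 80 °C
Reagents that add atoms: none
Why: In this Suzuki–Miyaura coupling, oxidative addition to zerovalent palladium should prefer the bromide with only one ortho neighbour (benzoyl and H) over the bromide wedged between benzoyl and methyl, so one equivalent of boronic acid should couple at the less hindered C–Br.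

Step 3
Reactants: 6 [2-bromo-6-(4-methoxyphenyl)-3-methylphenyl](phenyl)methanone; 7 1-ethynyl-4-methoxybenzene
Product: 8 {6-(4-methoxyphenyl)-2-[(4-methoxyphenyl)ethynyl]-3-methylphenyl}(phenyl)methanone
Conditions: 7 (1.3 equiv), PdCl2(MeCN)2 (3 mol %), XPhos (9 mol %), Cs2CO3 (2.5 equiv), MeCN, 80 °C
Reagents that add atoms: none
Why: A copper-free Sonogashira coupling with a bulky biarylphosphine should force oxidative addition at the doubly ortho-substituted bromide, and the non-enolisable diaryl ketone should be inert under these conditions.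

Step 4
Reactants: 8 {6-(4-methoxyphenyl)-2-[(4-methoxyphenyl)ethynyl]-3-methylphenyl}(phenyl)methanone; 9 penta-1,4-diene
Product: 12 racemic 2-ethenyl-1-{6-(4-methoxyphenyl)-2-[(4-methoxyphenyl)ethynyl]-3-methylphenyl}-1-phenylbut-3-en-1-ol, via pentadienyllithium 10 (not isolated), via pentadienylzinc chloride 11 (not isolated)
Conditions: 9 (1.6 equiv), n-BuLi (1.5 equiv), THF, −78 to 0 °C; ZnCl2 (1.6 equiv), −78 °C; then 8, −78 to −20 °C; cold aq. NH4Cl
Reagents that add atoms: none
Why: Pentadienylzinc reagents add to carbonyl groups as allylmetals through a six-membered SE2′ transition state at their central carbon, which should give the branched bis-vinyl carbinol; the new carbinol centre forms as a racemate and is later flattened to the exocyclic alkene, so no stereocontrol is needed.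

Step 5
Reactants: 12 racemic 2-ethenyl-1-{6-(4-methoxyphenyl)-2-[(4-methoxyphenyl)ethynyl]-3-methylphenyl}-1-phenylbut-3-en-1-ol
Product: 18 selaginellin A di-O-methyl ether, via dilithio pentadienyl alkoxide 13 (not isolated), via phenyl dienoate 14 (not isolated), via dienylketene 15 (not isolated), via cyclohexa-2,4-dienone 16 (not isolated), via hydroxyphenyl carbinol 17 (not isolated)
Conditions: sec-BuLi (2.2 equiv), TMEDA (2.2 equiv), THF, −78 to −40 °C; added by cannula to (PhO)2CO (1.2 equiv), THF, −78 °C; −78 to 25 °C; then 1 M HCl, THF, 25 °C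
Reagents that add atoms: diphenyl carbonate, O=C(Oc1ccccc1)Oc1ccccc1
Why: Proposed new method: the lithium alkoxide of 12 should direct sec-BuLi to the doubly allylic C–H, and the 3-substituted pentadienyllithium 13 should be C-acylated at its open terminus by diphenyl carbonate to phenyl ester 14; on warming, the internal alkoxide (or LiOPh) enolises the ester, phenoxide leaves (E1cB), and dienylketene 15 closes by thermal disrotatory 6π electrocyclisation, its C=O carbon bonding to the terminal CH2 of the remaining vinyl group, to dienone 16, which enolises to phenol 17, and dilute acid then ionises the para-hydroxy-substituted triaryl carbinol with loss of water to quinone methide 18. The closest known reaction types are the benzannulation of 3,5-dienoic acids through mixed anhydrides and dienylketenes (the same 6π closure as in the Danheiser benzannulation), the ketene-forming E1cB fragmentation of aryl ester enolates, and the acylation of pentadienyl anions; new is their union into a one-flask [5+1] annulation in which a carbonate delivers the carbonyl carbon. The six-membered ring closes by pericyclic 6π electrocyclisation over C1 to C6, and the enolisation to the phenol makes the closure irreversible. No stereocentre is created, and the racemic carbinol centre of 12 becomes the sp2 exocyclic carbon. The step needs terminal rather than central acylation (enforced by the fully substituted carbinol carbon beside the central carbon), C- rather than O-acylation (favoured by the hindered tertiary alkoxide and the inverse addition), and the 3E geometry with the acyl arm cis to the vinyl arm (favoured because the bulky carbinol substituent pushes the pentadienyl anion out of the W shape, and correctable at the delocalised enolate stage); the two vinyl arms are equivalent, so either terminus gives the same ring.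

Step 6
Reactants: 18 selaginellin A di-O-methyl ether
Product: 19 selaginellin A
Conditions: BBr3 (6 equiv), CH2Cl2, −78 to 0 °C; then ice water
Reagents that add atoms: none
Why: BBr3 cleaves aryl methyl ethers by O–B complexation and bromide attack at the methyl group (Lewis acid ether cleavage), while the quinone methide should only be complexed reversibly at its carbonyl oxygen and be regenerated on aqueous work-up.

**Compound list**

1 | 2,4-dibromotoluene | Cc1ccc(Br)cc1Br | starting material
2 | N-methoxy-N-methylbenzamide | CON(C)C(=O)c1ccccc1 | starting material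
3 | (2,6-dibromo-3-methylphenyl)lithium | [Li]c1c(Br)ccc(C)c1Br | intermediate
4 | (2,6-dibromo-3-methylphenyl)(phenyl)methanone | Cc1ccc(Br)c(C(=O)c2ccccc2)c1Br | intermediate
5 | (4-methoxyphenyl)boronic acid | COc1ccc(B(O)O)cc1 | starting material
6 | [2-bromo-6-(4-methoxyphenyl)-3-methylphenyl](phenyl)methanone | Cc1ccc(-c2ccc(OC)cc2)c(C(=O)c2ccccc2)c1Br | intermediate
7 | 1-ethynyl-4-methoxybenzene | C#Cc1ccc(OC)cc1 | starting material
8 | {6-(4-methoxyphenyl)-2-[(4-methoxyphenyl)ethynyl]-3-methylphenyl}(phenyl)methanone | Cc1ccc(-c2ccc(OC)cc2)c(C(=O)c2ccccc2)c1C#Cc1ccc(OC)cc1 | intermediate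
9 | penta-1,4-diene | C=CCC=C | starting material
10 | pentadienyllithium (penta-2,4-dien-1-yllithium) | [Li]CC=CC=C | intermediate
11 | pentadienylzinc chloride | Cl[Zn]CC=CC=C | intermediate
12 | racemic 2-ethenyl-1-{6-(4-methoxyphenyl)-2-[(4-methoxyphenyl)ethynyl]-3-methylphenyl}-1-phenylbut-3-en-1-ol | Cc1ccc(-c2ccc(OC)cc2)c(C(O)(c2ccccc2)C(C=C)C=C)c1C#Cc1ccc(OC)cc1 | intermediate
13 | dilithio species of 12 (lithium alkoxide and 3-substituted pentadienyllithium, drawn in its terminal σ form; racemic) | Cc1ccc(-c2ccc(OC)cc2)c(C(O[Li])(c2ccccc2)C(C=C)=CC[Li])c1C#Cc1ccc(OC)cc1 | intermediate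
14 | phenyl (3E)-4-[aryl(lithiooxy)(phenyl)methyl]hexa-3,5-dienoate, aryl = 6-(4-methoxyphenyl)-2-[(4-methoxyphenyl)ethynyl]-3-methylphenyl (racemic) | Cc1ccc(-c2ccc(OC)cc2)c(C(O[Li])(c2ccccc2)/C(C=C)=C/CC(=O)Oc2ccccc2)c1C#Cc1ccc(OC)cc1 | intermediate
15 | (3E)-4-[aryl(hydroxy)(phenyl)methyl]hexa-1,3,5-trien-1-one (dienylketene, same aryl group; racemic) | Cc1ccc(-c2ccc(OC)cc2)c(C(O)(c2ccccc2)/C(C=C)=C/C=C=O)c1C#Cc1ccc(OC)cc1 | intermediate
16 | 4-[aryl(hydroxy)(phenyl)methyl]cyclohexa-2,4-dien-1-one (same aryl group; racemic) | Cc1ccc(-c2ccc(OC)cc2)c(C(O)(c2ccccc2)C2=CCC(=O)C=C2)c1C#Cc1ccc(OC)cc1 | intermediate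
17 | 4-[aryl(hydroxy)(phenyl)methyl]phenol (same aryl group; racemic) | Cc1ccc(-c2ccc(OC)cc2)c(C(O)(c2ccccc2)c2ccc(O)cc2)c1C#Cc1ccc(OC)cc1 | intermediate
18 | selaginellin A di-O-methyl ether, 4-[{6-(4-methoxyphenyl)-2-[(4-methoxyphenyl)ethynyl]-3-methylphenyl}(phenyl)methylidene]cyclohexa-2,5-dien-1-one | Cc1ccc(-c2ccc(OC)cc2)c(C(=C2C=CC(=O)C=C2)c2ccccc2)c1C#Cc1ccc(OC)cc1 | intermediate
19 | selaginellin A, 4-[{6-(4-hydroxyphenyl)-2-[(4-hydroxyphenyl)ethynyl]-3-methylphenyl}(phenyl)methylidene]cyclohexa-2,5-dien-1-one | Cc1ccc(-c2ccc(O)cc2)c(C(=C2C=CC(=O)C=C2)c2ccccc2)c1C#Cc1ccc(O)cc1 | target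

Total step count: 6. Longest linear sequence: 6 steps (1 to 19).

**Steps most likely to fail**

Step 5 (Proposed new method). The first-formed phenyl ester is more acidic than the diene and may quench unreacted pentadienyl anion by proton transfer; the tertiary alkoxide may be O-acylated; and phenoxide may add back to the ketene faster than the ring closes. The fallback uses known chemistry, sets out from 12 and comes back at 18. Compound 12 is metalated as in step 5 (13) and the anion is quenched with CO2 gas at −78 °C (carboxylation of a pentadienyl anion), which after acidification to pH 4 should give the hydroxy dienoic acid F1. F1 with ClCO2Et (3 equiv) and Et3N (4 equiv) in THF at 0 to 25 °C should form the mixed carbonic anhydride F2, which loses ethyl carbonate to ketene 15 and closes through 16 to phenol 17; the excess chloroformate traps 17 as the aryl ethyl carbonate F3 (the known mixed-anhydride benzannulation of 3,5-dienoic acids). NaOH in MeOH/H2O followed by 1 M HCl should cleave the carbonate and dehydrate 17 to 18.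

Step 4. Addition to the shielded carbonyl may not take place, or it may be reversible (retro-allylation), which would drain the branched adduct to the linear terminal adduct. The fallback sets out from 8 and comes back at 12. NaBH4 in THF/MeOH should reduce 8 to the benzhydrol F4; NaH and (2E)-5-bromopenta-1,3-diene in DMF should give the pentadienyl ether F5; n-BuLi in THF at −78 °C should remove the doubly benzylic O–CH proton, and the [2,3]-Wittig rearrangement then delivers this carbon to the central carbon of the pentadienyl unit. The congested C–C bond is thus formed intramolecularly, giving 12 after aqueous work-up.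

Step 6. During the Lewis acidic ether cleavage, HBr or the borane may add across the electron-rich diaryl alkyne, and the boron-bound triaryl cation may close onto the neighbouring anisyl ring in a Friedel–Crafts reaction. The fallback replaces the methyl ethers by silyl ethers from the start; it sets out from 4 and comes back at 19. Compound 4 is coupled as in step 2 (K3PO4 as base, toluene with little water) with [4-(tert-butyldimethylsilyloxy)phenyl]boronic acid to the bromo ketone F6, then as in step 3 with tert-butyl(4-ethynylphenoxy)dimethylsilane to the alkynyl ketone F7. F7 is pentadienylated as in step 4 to the carbinol F8 and annulated as in step 5 to the bis-silyl quinone methide F9. Bu4NF in THF at 0 °C followed by AcOH should remove both silyl groups and give 19.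

Further compounds
F1 | step 5 | (3E)-4-[aryl(hydroxy)(phenyl)methyl]hexa-3,5-dienoic acid, aryl = 6-(4-methoxyphenyl)-2-[(4-methoxyphenyl)ethynyl]-3-methylphenyl (racemic) | Cc1ccc(-c2ccc(OC)cc2)c(C(O)(c2ccccc2)/C(C=C)=C/CC(=O)O)c1C#Cc1ccc(OC)cc1
F2 | step 5 | mixed anhydride of F1 with ethyl hydrogen carbonate | Cc1ccc(-c2ccc(OC)cc2)c(C(O)(c2ccccc2)/C(C=C)=C/CC(=O)OC(=O)OCC)c1C#Cc1ccc(OC)cc1
F3 | step 5 | ethyl 4-[aryl(hydroxy)(phenyl)methyl]phenyl carbonate (same aryl group; racemic) | Cc1ccc(-c2ccc(OC)cc2)c(C(O)(c2ccccc2)c2ccc(OC(=O)OCC)cc2)c1C#Cc1ccc(OC)cc1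
F4 | step 4 | racemic {6-(4-methoxyphenyl)-2-[(4-methoxyphenyl)ethynyl]-3-methylphenyl}(phenyl)methanol | Cc1ccc(-c2ccc(OC)cc2)c(C(O)c2ccccc2)c1C#Cc1ccc(OC)cc1
F5 | step 4 | racemic (2E)-penta-2,4-dien-1-yl ether of F4 | Cc1ccc(-c2ccc(OC)cc2)c(C(OC/C=C/C=C)c2ccccc2)c1C#Cc1ccc(OC)cc1
F6 | step 6 | {2-bromo-6-[4-(tert-butyldimethylsilyloxy)phenyl]-3-methylphenyl}(phenyl)methanone | Cc1ccc(-c2ccc(O[Si](C)(C)C(C)(C)C)cc2)c(C(=O)c2ccccc2)c1Br
F7 | step 6 | bis-TBS analogue of ketone 8 | Cc1ccc(-c2ccc(O[Si](C)(C)C(C)(C)C)cc2)c(C(=O)c2ccccc2)c1C#Cc1ccc(O[Si](C)(C)C(C)(C)C)cc1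
F8 | step 6 | bis-TBS analogue of carbinol 12 (racemic) | Cc1ccc(-c2ccc(O[Si](C)(C)C(C)(C)C)cc2)c(C(O)(c2ccccc2)C(C=C)C=C)c1C#Cc1ccc(O[Si](C)(C)C(C)(C)C)cc1
F9 | step 6 | selaginellin A bis(tert-butyldimethylsilyl) ether | Cc1ccc(-c2ccc(O[Si](C)(C)C(C)(C)C)cc2)c(C(=C2C=CC(=O)C=C2)c2ccccc2)c1C#Cc1ccc(O[Si](C)(C)C(C)(C)C)cc1
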